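**Retrosynthetic overview**
1. Target 17 comes from octabenzyl ether 16 by global O‑debenzylation under neutral conditions.
2. 16 comes from 2'‑hydroxychalcone 15 by closing the O1–C2 bond in an enantioselective intramolecular oxa‑Michael addition; this is the only ring formed in the route (ring C of the flavanone) and it sets C2.
3. 15 comes from biaryl aldehyde 11 and acetophenone 13 (from phloroacetophenone) by Claisen–Schmidt condensation.
4. 11 comes from 8‑iodo‑tetra‑O‑benzylluteolin 5 and bromoaldehyde 8 (via boronate 10) by Suzuki–Miyaura coupling, which makes the 6'–8'' biaryl bond.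
5. The flavone rings are bought intact as luteolin 1; rings A and B of the flavanone come from phloroacetophenone and 3,4‑bis(benzyloxy)benzaldehyde.

Assumption: the SMILES fixes only C2, which is (R) by CIP (the mirror image of the usual natural (2S) flavanone series); the 6'–8'' biaryl axis is undefined and is treated as equilibrating and not controlled.

**Step 1**
Reactants: 1 luteolin; 2 benzyl bromide
Product: 3 5,7-bis(benzyloxy)-2-[3,4-bis(benzyloxy)phenyl]-4H-chromen-4-one (tetra‑O‑benzylluteolin)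
Conditions: BnBr (6 equiv), K2CO3 (8 equiv), DMF, 80 °C, 16 h
Reagents that add atoms: benzyl bromide (2), BrCc1ccccc1
Why: Williamson ether synthesis; excess bromide and heat in DMF also alkylate the chelated 5‑OH, which must be capped to steer the next step to C8.

**Step 2**
Reactants: 3 tetra‑O‑benzylluteolin; 4 N‑iodosuccinimide
Product: 5 5,7-bis(benzyloxy)-2-[3,4-bis(benzyloxy)phenyl]-8-iodo-4H-chromen-4-one
Conditions: NIS (1.1 equiv), CF3CO2H (0.3 equiv), CH2Cl2/MeCN, 0 °C to rt, dark
Reagents that add atoms: N‑iodosuccinimide (4), O=C1CCC(=O)N1I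
Why: Electrophilic aromatic iodination; 5,7‑dialkoxyflavones with O5 capped react at C8 (C6 lies between two benzyloxy groups and is favoured only when 5‑OH is free), while ring B and C3 are much less nucleophilic.

**Step 3**
Reactants: 6 3,4‑bis(benzyloxy)benzaldehyde; 7 bromine
Product: 8 4,5-bis(benzyloxy)-2-bromobenzaldehyde
Conditions: Br2 (1.1 equiv), NaOAc (1.5 equiv), AcOH/CH2Cl2, rt
Reagents that add atoms: bromine (7), BrBr
Why: Electrophilic aromatic bromination para to the 3‑benzyloxy group and ortho to the formyl group (the same position as in veratraldehyde bromination); NaOAc buffers HBr so the benzyl ethers survive.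

**Step 4**
Reactants: 8 4,5‑bis(benzyloxy)‑2‑bromobenzaldehyde; 9 bis(pinacolato)diboron; 5 8‑iodo‑tetra‑O‑benzylluteolin
Product: 11 4,5-bis(benzyloxy)-2-{5,7-bis(benzyloxy)-2-[3,4-bis(benzyloxy)phenyl]-4-oxo-4H-chromen-8-yl}benzaldehyde, via arylboronate 10 (not isolated)
Conditions: 8 (1.3 equiv), B2pin2 (1.4 equiv), PdCl2(dppf) (3 mol %), KOAc (3 equiv), dioxane, 90 °C, 4 h; then 5 (1.0 equiv), Pd(OAc)2 (5 mol %), SPhos (10 mol %), 2 M aq K3PO4 (3 equiv), 90 °C, 12 h
Reagents that add atoms: bis(pinacolato)diboron (9), CC1(C)OB(OC1(C)C)B1OC(C)(C)C(C)(C)O1 — it supplies only the boronate group of intermediate 10; none of its atoms remain in 11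
Why: Miyaura borylation followed in the same pot by Suzuki–Miyaura coupling; the SPhos–palladium catalyst handles the tri‑ortho‑substituted biaryl and couples faster than the ortho‑formyl boronate protodeboronates, and aldehyde, flavone and benzyl ethers are inert.

**Step 5**
Reactants: 12 2',4',6'‑trihydroxyacetophenone; 2 benzyl bromide
Product: 13 1-[2,4-bis(benzyloxy)-6-hydroxyphenyl]ethan-1-one
Conditions: BnBr (2.05 equiv), K2CO3 (2.2 equiv), acetone, reflux
Reagents that add atoms: benzyl bromide (2), BrCc1ccccc1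
Why: Williamson ether synthesis; the hydroxyl hydrogen‑bonded to the acetyl carbonyl is the least nucleophilic, so two equivalents of bromide alkylate the other two selectively.

**Step 6**
Reactants: 11 biaryl aldehyde; 13 1‑[2,4‑bis(benzyloxy)‑6‑hydroxyphenyl]ethan‑1‑one
Product: 15 (2E)-1-[2,4-bis(benzyloxy)-6-hydroxyphenyl]-3-(4,5-bis(benzyloxy)-2-{5,7-bis(benzyloxy)-2-[3,4-bis(benzyloxy)phenyl]-4-oxo-4H-chromen-8-yl}phenyl)prop-2-en-1-one, via aldol adduct 14 (not isolated)
Conditions: KOH (10 equiv, 50 % aq), EtOH/THF 1:1, rt, 36–48 h; poured into ice‑cold 1 M HCl (pH 4)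
Reagents that add atoms: none
Why: Claisen–Schmidt condensation (aldol addition then E1cB dehydration) gives the E‑enone; in strong base the product rests as the open chalcone phenoxide and does not cyclise, the only enolisable ketone is 13, and the fully etherified 2‑arylchromone tolerates KOH at rt.

**Step 7**
Reactants: 15 2'‑hydroxychalcone
Product: 16 (2R)-5,7-bis(benzyloxy)-2-(4,5-bis(benzyloxy)-2-{5,7-bis(benzyloxy)-2-[3,4-bis(benzyloxy)phenyl]-4-oxo-4H-chromen-8-yl}phenyl)-2,3-dihydro-4H-chromen-4-one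
Conditions: 1-[3,5-bis(trifluoromethyl)phenyl]-3-(3,3-dimethyl-1-{[tris(4-methoxyphenyl)-λ5-phosphanylidene]amino}butan-2-yl)thiourea (5 mol %, enantiomer giving the (2R)‑flavanone), dry toluene (0.05 M), 0 °C; AcOH quench at about 90–95 % conversion; unreacted 15 recovered
Reagents that add atoms: none
Why: Proposed new method: a chiral bifunctional iminophosphorane–thiourea organosuperbase is used for a 6‑endo‑trig intramolecular oxa‑Michael addition of an unactivated 2'‑hydroxy‑6'‑alkoxychalcone, where the P=N base fully ionises the chelated 2'‑OH (breaking the OH···O=C hydrogen bond and releasing the rotamer in which the phenoxide faces C‑β), the chiral aminophosphonium N–H holds the phenoxide while the thiourea binds the enone oxygen and stabilises the developing enolate, the tert‑butyl wall of the appropriate enantiomer is expected to leave only the Re face of C‑β open so that the new O1–C2 bond gives (2R), and proton transfer from unreacted phenol turns the catalyst over while that same phenol buffers the base and so blocks retro‑oxa‑Michael (E1cB) racemisation as long as the run is quenched before full conversion; the closest known reaction types are the amine–thiourea‑catalysed oxa‑Michael cyclisation of activated alkylidene β‑ketoesters to flavanones and iminophosphorane‑catalysed oxa‑Michael additions of alcohols to unsaturated esters.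

**Step 8**
Reactants: 16 octabenzyl (2R)‑flavanone
Product: 17 (2R)-2-{2-[2-(3,4-dihydroxyphenyl)-5,7-dihydroxy-4-oxo-4H-chromen-8-yl]-4,5-dihydroxyphenyl}-5,7-dihydroxy-2,3-dihydro-4H-chromen-4-one
Conditions: H2 (1 atm), Pd/C (10 wt % Pd), THF/MeOH 1:1, rt, stopped at the end of H2 uptake; filtered under argon
Reagents that add atoms: none
Why: Hydrogenolysis of the eight benzyl ethers under neutral conditions, so C2 cannot epimerise through acid‑ or base‑induced ring opening; the flavone C2=C3 bond and the aryl ketones are not reduced at 1 atm and rt.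

**Compound list**
1 | luteolin | O=c1cc(-c2ccc(O)c(O)c2)oc2cc(O)cc(O)c12 | starting material
2 | benzyl bromide | BrCc1ccccc1 | starting material
3 | 5,7-bis(benzyloxy)-2-[3,4-bis(benzyloxy)phenyl]-4H-chromen-4-one | O=c1cc(-c2ccc(OCc3ccccc3)c(OCc3ccccc3)c2)oc2cc(OCc3ccccc3)cc(OCc3ccccc3)c12 | intermediate
4 | N-iodosuccinimide | O=C1CCC(=O)N1I | starting material
5 | 5,7-bis(benzyloxy)-2-[3,4-bis(benzyloxy)phenyl]-8-iodo-4H-chromen-4-one | O=c1cc(-c2ccc(OCc3ccccc3)c(OCc3ccccc3)c2)oc2c(I)c(OCc3ccccc3)cc(OCc3ccccc3)c12 | intermediate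
6 | 3,4-bis(benzyloxy)benzaldehyde | O=Cc1ccc(OCc2ccccc2)c(OCc2ccccc2)c1 | starting material
7 | bromine | BrBr | starting material
8 | 4,5-bis(benzyloxy)-2-bromobenzaldehyde | O=Cc1cc(OCc2ccccc2)c(OCc2ccccc2)cc1Br | intermediate
9 | bis(pinacolato)diboron | CC1(C)OB(OC1(C)C)B1OC(C)(C)C(C)(C)O1 | starting material
10 | 4,5-bis(benzyloxy)-2-(4,4,5,5-tetramethyl-1,3,2-dioxaborolan-2-yl)benzaldehyde | O=Cc1cc(OCc2ccccc2)c(OCc2ccccc2)cc1B1OC(C)(C)C(C)(C)O1 | intermediate
11 | 4,5-bis(benzyloxy)-2-{5,7-bis(benzyloxy)-2-[3,4-bis(benzyloxy)phenyl]-4-oxo-4H-chromen-8-yl}benzaldehyde | O=Cc1cc(OCc2ccccc2)c(OCc2ccccc2)cc1-c1c(OCc2ccccc2)cc(OCc2ccccc2)c2c(=O)cc(-c3ccc(OCc4ccccc4)c(OCc4ccccc4)c3)oc12 | intermediate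
12 | 2',4',6'-trihydroxyacetophenone | CC(=O)c1c(O)cc(O)cc1O | starting material
13 | 1-[2,4-bis(benzyloxy)-6-hydroxyphenyl]ethan-1-one | CC(=O)c1c(O)cc(OCc2ccccc2)cc1OCc1ccccc1 | intermediate
14 | 1-[2,4-bis(benzyloxy)-6-hydroxyphenyl]-3-(4,5-bis(benzyloxy)-2-{5,7-bis(benzyloxy)-2-[3,4-bis(benzyloxy)phenyl]-4-oxo-4H-chromen-8-yl}phenyl)-3-hydroxypropan-1-one (racemic aldol adduct) | O=C(CC(O)c1cc(OCc2ccccc2)c(OCc2ccccc2)cc1-c1c(OCc2ccccc2)cc(OCc2ccccc2)c2c(=O)cc(-c3ccc(OCc4ccccc4)c(OCc4ccccc4)c3)oc12)c1c(O)cc(OCc2ccccc2)cc1OCc1ccccc1 | intermediate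
15 | (2E)-1-[2,4-bis(benzyloxy)-6-hydroxyphenyl]-3-(4,5-bis(benzyloxy)-2-{5,7-bis(benzyloxy)-2-[3,4-bis(benzyloxy)phenyl]-4-oxo-4H-chromen-8-yl}phenyl)prop-2-en-1-one | O=C(/C=C/c1cc(OCc2ccccc2)c(OCc2ccccc2)cc1-c1c(OCc2ccccc2)cc(OCc2ccccc2)c2c(=O)cc(-c3ccc(OCc4ccccc4)c(OCc4ccccc4)c3)oc12)c1c(O)cc(OCc2ccccc2)cc1OCc1ccccc1 | intermediate
16 | (2R)-5,7-bis(benzyloxy)-2-(4,5-bis(benzyloxy)-2-{5,7-bis(benzyloxy)-2-[3,4-bis(benzyloxy)phenyl]-4-oxo-4H-chromen-8-yl}phenyl)-2,3-dihydro-4H-chromen-4-one | O=C1C[C@H](c2cc(OCc3ccccc3)c(OCc3ccccc3)cc2-c2c(OCc3ccccc3)cc(OCc3ccccc3)c3c(=O)cc(-c4ccc(OCc5ccccc5)c(OCc5ccccc5)c4)oc23)Oc2cc(OCc3ccccc3)cc(OCc3ccccc3)c21 | intermediate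
17 | (2R)-2-{2-[2-(3,4-dihydroxyphenyl)-5,7-dihydroxy-4-oxo-4H-chromen-8-yl]-4,5-dihydroxyphenyl}-5,7-dihydroxy-2,3-dihydro-4H-chromen-4-one | O=C1C[C@H](c2cc(O)c(O)cc2-c2c(O)cc(O)c3c(=O)cc(-c4ccc(O)c(O)c4)oc23)Oc2cc(O)cc(O)c21 | target

**Totals**
Total step count: 8. Longest linear sequence: 6 steps (1, 2, 4, 6, 7, 8).

**Steps most likely to fail**

Step 7 (the proposed cyclisation). The rate may be low on this electron‑rich, hindered enone, and the face selectivity may be eroded by slowly rotating biaryl conformers or by product racemisation near full conversion. The sense of induction must be checked: (2R) should show a negative Cotton effect near 330 nm and a positive one near 290 nm. Fallback with known chemistry, setting out from 15: cyclise with NaOAc in refluxing EtOH/THF to the racemate, a 1:1 mixture of 16 and its mirror image, the (2S)‑flavanone F2. Separate the two on a preparative amylose tris(3,5‑dimethylphenylcarbamate) column by supercritical fluid chromatography. Return F2 to 15 by ring opening with KOH in EtOH/THF and cold acidification, and cycle it again. This comes back to the route at 16.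

Step 4 (one‑pot borylation and hindered coupling). The ortho‑formyl boronate 10 may protodeboronate before it couples with the di‑ortho‑substituted iodide. The fallback reverses the roles of the partners and sets out from 5: Miyaura borylation (B2pin2, PdCl2(dppf), KOAc, dioxane, 90 °C) gives the isolated flavone boronate 5,7‑bis(benzyloxy)‑2‑[3,4‑bis(benzyloxy)phenyl]‑8‑(4,4,5,5‑tetramethyl‑1,3,2‑dioxaborolan‑2‑yl)‑4H‑chromen‑4‑one F1. F1 is then coupled with bromide 8 (Pd(OAc)2, SPhos, aq K3PO4, toluene, 90 °C), where the ortho‑formyl group now speeds oxidative addition and no formyl‑bearing boron species is present. This comes back to the route at 11.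

Step 8 (eightfold hydrogenolysis). Possible problems are incomplete debenzylation of poorly soluble partly deprotected material, slow reduction of the flavone C2=C3 bond, or hydrogenolytic opening of the benzylic O1–C2 bond. The fallback replaces reduction by Lewis‑acid cleavage and sets out from 16: BCl3 (16 equiv) with pentamethylbenzene (24 equiv) as benzyl‑cation scavenger in CH2Cl2 at −78 °C, quenched cold with MeOH/water. It comes back to the route at 17, and no new compound arises on this way (F0).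

**Further compounds**
F1 | step 4 | 5,7-bis(benzyloxy)-2-[3,4-bis(benzyloxy)phenyl]-8-(4,4,5,5-tetramethyl-1,3,2-dioxaborolan-2-yl)-4H-chromen-4-one | O=c1cc(-c2ccc(OCc3ccccc3)c(OCc3ccccc3)c2)oc2c(B3OC(C)(C)C(C)(C)O3)c(OCc3ccccc3)cc(OCc3ccccc3)c12
F2 | step 7 | (2S)-5,7-bis(benzyloxy)-2-(4,5-bis(benzyloxy)-2-{5,7-bis(benzyloxy)-2-[3,4-bis(benzyloxy)phenyl]-4-oxo-4H-chromen-8-yl}phenyl)-2,3-dihydro-4H-chromen-4-one | O=C1C[C@@H](c2cc(OCc3ccccc3)c(OCc3ccccc3)cc2-c2c(OCc3ccccc3)cc(OCc3ccccc3)c3c(=O)cc(-c4ccc(OCc5ccccc5)c(OCc5ccccc5)c4)oc23)Oc2cc(OCc3ccccc3)cc(OCc3ccccc3)c21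
F0 | step 8 | none | none
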